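0.0400 mM of free catalyst: this is the surviving catalyst S, the charge of free catalyst minus the stray impurity, which the poisoning step takes up one for one. The stray impurity is the limiting reagent of that step, with 0.32 mM against 0.360 mM of catalyst.

substrate 0.10 M; gas phase 10 mM (held); protic impurity 2.00 mM; free catalyst 0.36 mol%; stray impurity 0.32 mM; time 15 min

    gas phase ⇌ dissolved gas, rate k1*(csat - [dissolved gas]) (k1 = 0.0087 /s, csat = 10 mM)
    substrate + dissolved gas + free catalyst ⇌ free catalyst + product (K2 = 190 /M, k2 = 480 /M²/s)
    dissolved gas + protic impurity → quenched reagent (k3 = 1.2 /M/s)
    free catalyst + stray impurity → spent catalyst (k4 = 93 /M/s)

- product at 15 min, in percent of the substrate charged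
- the change that raises the amount of product at 15 min, in percent of the substrate charged most ("none" if none brings more than 2 percentage points) (north-east / north / east / none)
- amount of product at 15 min, in percent of the substrate charged, after north

- at the start none of the gas is dissolved
- run time (flask): 15 min

1. First estimate: take the dissolved gas at its saturation value c and the catalyst at S. Product then relaxes towards the equilibrium share Kc/(1+Kc) = 65.5%, where K is the equilibrium constant of the product step. The relaxation rate is kS(c+1/K), with k the rate constant of that step. By 15 min this gives 15.2%.

2. Objection: the gas has to arrive. The reaction draws on dissolved gas at r = kS times the charged substrate, 0.00192 /s, and the transfer coefficient a is 0.0087 /s. Setting transfer equal to net reaction multiplies the rate by a/(a+r), giving L = 0.0144 /min. The estimate falls to 12.7%.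

3. Objection: the protic impurity consumes gas. It can take 2.00 mM, against 78.3 mM that transfer can bring, so it is dropped.

4. Objection: the poisoning takes time. The excess catalyst adds an exposure ln(charge/S)/(k'S) = 9.84 min at S, with k' the poisoning constant. Counted in full, this lifts the estimate to 19.7%. But the excess falls at first on a scale of about 0.560 min, shorter than the 1.92 min the gas needs to come up, while its tail runs on about 4.48 min, longer than that. Part of that exposure meets thin gas and part does not, so this reckoning puts the yield between the two figures, and the next step carries on the lower formula, which leaves this exposure out.

5. Changes: doubling the catalyst makes S 0.400 mM, ten times as much, and r now exceeds a. The same formula gives 36.7%. Doubling saturation gives 23.8%, and doubling transfer gives 13.9%. The choice is north.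

The forecast gives 14% (11% to 17%), north, and 40% (34% to 45%) after that change, which “moves the run to being limited by gas transfer and the reverse reaction”. The carried formula lies lower on both yields, inside those ranges.

The flask gives 14.1%, and 37.8% after north, a gain of 24 percentage points. At 15.0 min the flask held 11.5% of its catalyst free and 88.5% spent, while S is 11.1% of the charge. For the neighbour flask with 0.9 mol% of free catalyst, S is 0.580 mM, or 64.4% of its charge, and the formula gives 39.2%. That neighbour flask ended with 64.4% of its catalyst free and 41.2% product.

(The constants were drawn at random within sensible limits; no experiment stands behind them.)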